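**Plan**

- Retrosynthesis: (a) both CHO groups come last from dimethyl acetals; (b) the ring is opened at the bond between the CH2 next to the carbinol carbon and the methyl-bearing alkene carbon, giving a but-2-ynyl alkyne and a terminal epoxide; (c) the epoxide comes from a γ-lactone carbonyl plus one carbon; (d) the enal C=C from aldol/elimination; (e) the bond between the two ring CH centres (formyl-bearing and side-chain-bearing) from a Michael addition; (f) the lactone from an auxiliary alkylation.
- Forward: lactone 9, menthyloxybutenolide 12 and pent-3-ynal 11 are joined in one pot (19 of the 20 skeletal carbons). The acylal is converted into two acetals, the lactone carbonyl is homologated to the epoxide, the nine-membered ring (the only ring) is closed in step 15, and the acetals are hydrolysed.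
- Stereochemistry: the side-chain centre comes from the (R)-benzyloxazolidinone alkylation; the adjacent ring CH from attack trans to the methylpentenyl group of the lactone enolate; the formyl-bearing CH from attack anti to the menthyloxy group of 12; the carbinol from (R)-CBS reduction, carried through the epoxide; the E ring alkene from syn addition across the alkyne; the (E)-enal from E1cB elimination.
- Enabling feature: the ring segment CH(OH)–CH2–C(CH3)=CH is a homoallylic alcohol attached through its CH2 to an E-trisubstituted alkene. This is the product pattern of syn addition of an epoxide CH2 and H across a methyl-capped alkyne. The Z ring alkene three atoms from the alkyne (a 1,4-enyne in the precursor) bends the chain and can hold nickel on the inner alkyne carbon.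

Key step: step 15

Remark: 1, 2, 5, 10 and 12 are taken as commercial; centres left open in a SMILES (carbinol of 15 and 16, lactol carbon of 19) are epimer mixtures that converge later; 22 is drawn as the open hydroxy ketone, which equilibrates with its five-membered hemiketal.

**Route**

Step 1
Reactants: 1 6-methylhept-5-enoic acid; 2 (R)-4-benzyloxazolidin-2-one
Product: 4 (R)-4-benzyl-3-(6-methylhept-5-enoyl)oxazolidin-2-one, via mixed pivalic anhydride 3 (not isolated)
Conditions: t-BuCOCl, Et3N, THF, −20 °C; then 2, LiCl, −20 °C → rt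
Reagents that add atoms: none
Why: N-acylation of the oxazolidinone through the mixed pivalic anhydride (auxiliary loading for an Evans alkylation), the anhydride being attacked at its less hindered acyl group.

Step 2
Reactants: 4 (R)-4-benzyl-3-(6-methylhept-5-enoyl)oxazolidin-2-one; 5 tert-butyl bromoacetate
Product: 7 tert-butyl (3S)-3-[(4R)-4-benzyl-2-oxooxazolidine-3-carbonyl]-7-methyloct-6-enoate, via sodium enolate 6 (not isolated)
Conditions: NaN(SiMe3)2, THF, −78 °C; then 5, −78 → −45 °C
Reagents that add atoms: none
Why: Evans asymmetric alkylation, in which the chelated (Z)-enolate is alkylated on the face away from the benzyl group, which should set the (S) side-chain centre.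

Step 3
Reactants: 7 tert-butyl (3S)-3-[(4R)-4-benzyl-2-oxooxazolidine-3-carbonyl]-7-methyloct-6-enoate
Product: 9 (4S)-4-(4-methylpent-3-en-1-yl)oxolan-2-one, via hydroxy ester 8 (not isolated)
Conditions: LiBH4, MeOH (1 equiv), Et2O, 0 °C; then p-TsOH (cat.), toluene, 70 °C
Reagents that add atoms: none
Why: reductive removal of the auxiliary at the imide carbonyl leaves the tert-butyl ester, and acid-catalysed lactonisation with loss of 2-methylpropene closes the γ-lactone without touching the stereocentre.

Step 4
Reactants: 10 pent-3-yn-1-ol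
Product: 11 pent-3-ynal
Conditions: Dess–Martin periodinane, NaHCO3, CH2Cl2, 0 °C; filtered solution used at once
Reagents that add atoms: none
Why: Dess–Martin oxidation under buffered, non-basic conditions should give the β,γ-alkynyl aldehyde without isomerisation to the allenal.

Step 5
Reactants: 9 (4S)-4-(4-methylpent-3-en-1-yl)oxolan-2-one; 12 (5R)-5-menthyloxyfuran-2(5H)-one; 11 pent-3-ynal
Product: 15 hydroxyalkyl bis-lactone (aldol adduct), via lactone enolate 13 (not isolated), via adduct enolate 14 (not isolated)
Conditions: LiN(i-Pr)2, THF, −78 °C; 12, −78 °C; then 11, −78 °C; AcOH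
Reagents that add atoms: none
Why: tandem Michael addition/aldol reaction on a 5-alkoxybutenolide, in which enolate 13 reacts trans to its methylpentenyl group and adds to 12 anti to the menthyloxy group (each ring fixes one of the two new CH centres), and enolate 14 is trapped by the aldehyde trans to the new substituent.

Step 6
Reactants: 15 hydroxyalkyl bis-lactone
Product: 17 (E)-pent-3-ynylidene bis-lactone, via mesylate 16 (not isolated)
Conditions: MeSO2Cl, Et3N, CH2Cl2, 0 °C; then DBU, 0 °C
Reagents that add atoms: none
Why: E1cB elimination of the β-mesyloxy lactone should give the conjugated alkylidene lactone as the favoured E isomer (chain trans to the lactone C=O) from both carbinol epimers.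

Step 7
Reactants: 17 (E)-pent-3-ynylidene bis-lactone
Product: 18 methyl (E)-enoate dimethyl acetal lactone
Conditions: MeOH, HC(OMe)3, camphorsulfonic acid (cat.), 40 °C
Reagents that add atoms: methanol (CO); trimethyl orthoformate (COC(OC)OC)
Why: acid-catalysed methanolysis of the 5-alkoxy-γ-lactone (an acylal) opens it to methyl ester plus dimethyl acetal and releases menthol, while the simple γ-lactone persists and no stereocentre is involved.

Step 8
Reactants: 18 methyl (E)-enoate dimethyl acetal lactone
Product: 19 allylic alcohol lactol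
Conditions: i-Bu2AlH (4.5 equiv), CH2Cl2, −78 °C; aq. potassium sodium tartrate
Reagents that add atoms: none
Why: diisobutylaluminium hydride reduction takes the conjugated methyl ester to the allylic alcohol (1,2-reduction) and stops at the lactol for the γ-lactone at −78 °C, the acetal being inert.

Step 9
Reactants: 19 allylic alcohol lactol
Product: 20 (E)-enal lactone
Conditions: Dess–Martin periodinane (3 equiv), NaHCO3, CH2Cl2, 0 °C → rt
Reagents that add atoms: none
Why: Dess–Martin oxidation converts the allylic alcohol into the enal and the lactol back into the lactone in one operation, restoring the carbonyl needed for chain extension.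

Step 10
Reactants: 20 (E)-enal lactone
Product: 21 bis(dimethyl acetal) lactone
Conditions: HC(OMe)3, MeOH, pyridinium p-toluenesulfonate (cat.), rt
Reagents that add atoms: trimethyl orthoformate (COC(OC)OC); methanol (CO)
Why: acetalisation of the enal, so that both future formyl carbons are dimethyl acetals, inert to the carbenoid, borane, base and nickel steps that follow.

Step 11
Reactants: 21 bis(dimethyl acetal) lactone
Product: 22 hydroxy chloromethyl ketone
Conditions: ICH2Cl, MeLi·LiBr, THF/Et2O, −78 °C; AcOH, −78 °C
Reagents that add atoms: chloroiodomethane (ClCI)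
Why: carbenoid homologation, in which chloromethyllithium made in the presence of the lactone adds once because the tetrahedral alkoxide is stable at −78 °C, giving the α-chloro ketone and freeing the primary hydroxyl.

Step 12
Reactants: 22 hydroxy chloromethyl ketone
Product: 23 acetoxy chloromethyl ketone
Conditions: Ac2O, pyridine, DMAP (cat.), CH2Cl2, 0 °C
Reagents that add atoms: acetic anhydride (CC(=O)OC(C)=O)
Why: acylation of the primary alcohol of the open-chain tautomer installs the acetate of the target and removes the hemiketal equilibrium.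

Step 13
Reactants: 23 acetoxy chloromethyl ketone
Product: 24 (R)-chlorohydrin
Conditions: (R)-2-methyl-CBS-oxazaborolidine, catecholborane, toluene, −78 → −40 °C
Reagents that add atoms: none
Why: Corey–Bakshi–Shibata reduction with the branched alkyl side as the large and CH2Cl as the small group should give the (R)-chlorohydrin under reagent control, and catecholborane at low temperature spares alkenes, alkyne and acetate.

Step 14
Reactants: 24 (R)-chlorohydrin
Product: 25 alkynyl (R)-epoxide
Conditions: NaH, THF, 0 °C
Reagents that add atoms: none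
Why: intramolecular Williamson closure (3-exo-tet) of the chlorohydrin alkoxide gives the terminal epoxide with the carbinol C–O bond, and so its configuration, untouched.

Step 15
Reactants: 25 alkynyl (R)-epoxide
Product: 27 cyclononadienol bis(dimethyl acetal), via diethylborinate 26 (not isolated)
Conditions: Ni(cod)2 (20 mol %), PBu3 (40 mol %), Et3B (3 equiv), Et2O, 0.005 M, rt, slow addition of 25; then aq. NH4Cl
Reagents that add atoms: none
Why: Proposed new method: zerovalent nickel should add oxidatively to the unhindered CH2–O bond of the epoxide, the tethered methyl alkyne inserts syn into the Ni–CH2 bond to give an oxanickelacyclohexene, and Et3B then takes the oxygen, puts an ethyl group on nickel and, after β-hydride elimination of ethene and C–H reductive elimination, releases the alkene with the new C–C bond and the new H cis. The closest known reaction is the nickel/phosphine/Et3B reductive coupling of alkynes with terminal epoxides to homoallylic alcohols, known between two molecules and for five- and six-membered rings. Here the nine-membered carbocycle closes in a 9-endo-dig sense at the alkyne (both alkyne carbons end up in the ring) with endo opening of the epoxide at its CH2 terminus, which is without precedent for a medium ring. No new stereocentre is formed: the carbinol keeps the configuration of the epoxide CH, and the E geometry of the ring alkene follows from the syn addition. The step needs C–C formation at the methyl-bearing alkyne carbon (nine-membered ring, endocyclic E alkene) and not at the inner carbon (eight-membered ring, exocyclic ethylidene); the small methyl cap favours this, and the Z-trisubstituted alkene three atoms away can stay bound to nickel only when nickel sits on the inner alkyne carbon. It also needs ring closure to outrun oligomerisation, which high dilution and the Z alkene holding both reacting ends on one side should help; acetals, acetate and the trisubstituted alkenes are inert to these reagents.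

Step 16
Reactants: 27 cyclononadienol bis(dimethyl acetal)
Product: 28 (2S)-2-[(1R,2R,3E,6E,9S)-2,3-diformyl-9-hydroxy-7-methylcyclonona-3,6-dien-1-yl]-6-methylhept-5-en-1-yl acetate
Conditions: oxalic acid, THF/H2O, 0 °C → rt
Reagents that add atoms: water (O)
Why: mild acid hydrolysis of the allylic and the aliphatic dimethyl acetal frees both aldehydes under conditions that should leave the acetate, the E/Z diene and the epimerisable CH next to the formyl group intact.

**Compound list**

1 | 6-methylhept-5-enoic acid | CC(C)=CCCCC(=O)O | starting material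
2 | (R)-4-benzyloxazolidin-2-one | O=C1N[C@H](Cc2ccccc2)CO1 | starting material
3 | 6-methylhept-5-enoic pivalic anhydride | CC(C)=CCCCC(=O)OC(=O)C(C)(C)C | intermediate
4 | (R)-4-benzyl-3-(6-methylhept-5-enoyl)oxazolidin-2-one | CC(C)=CCCCC(=O)N1[C@H](Cc2ccccc2)COC1=O | intermediate
5 | tert-butyl bromoacetate | CC(C)(C)OC(=O)CBr | starting material
6 | sodium (Z)-enolate of 4 | CC(C)=CCC/C=C(\O[Na])N1[C@H](Cc2ccccc2)COC1=O | intermediate
7 | tert-butyl (3S)-3-[(4R)-4-benzyl-2-oxooxazolidine-3-carbonyl]-7-methyloct-6-enoate | CC(C)=CCC[C@@H](CC(=O)OC(C)(C)C)C(=O)N1[C@H](Cc2ccccc2)COC1=O | intermediate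
8 | tert-butyl (3S)-3-(hydroxymethyl)-7-methyloct-6-enoate | CC(C)=CCC[C@@H](CC(=O)OC(C)(C)C)CO | intermediate
9 | (4S)-4-(4-methylpent-3-en-1-yl)oxolan-2-one | O=C1C[C@H](CCC=C(C)C)CO1 | intermediate
10 | pent-3-yn-1-ol | CC#CCCO | starting material
11 | pent-3-ynal | CC#CCC=O | intermediate
12 | (5R)-5-{[(1R,2S,5R)-5-methyl-2-(propan-2-yl)cyclohexyl]oxy}furan-2(5H)-one | O=C1C=C[C@H](O[C@@H]2C[C@H](C)CC[C@H]2C(C)C)O1 | starting material
13 | lithium enolate of 9 | [Li]OC1=C[C@H](CCC=C(C)C)CO1 | intermediate
14 | lithium enolate of the Michael adduct of 9 and 12 (new bond trans to menthyloxy and trans to methylpentenyl) | [Li]OC1=C[C@@H]([C@@H]2C(=O)OC[C@H]2CCC=C(C)C)[C@H](O[C@@H]3C[C@H](C)CC[C@H]3C(C)C)O1 | intermediate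
15 | aldol adduct: (5R)-menthyloxy γ-lactone carrying at its β-carbon C-3 of the oxolanone of 9 and at its α-carbon (trans) a 1-hydroxypent-3-ynyl group; carbinol epimers | CC#CCC(O)[C@H]1C(=O)O[C@@H](O[C@@H]3C[C@H](C)CC[C@H]3C(C)C)[C@@H]1[C@@H]2C(=O)OC[C@H]2CCC=C(C)C | intermediate
16 | methanesulfonate of 15 | CC#CCC(OS(C)(=O)=O)[C@H]1C(=O)O[C@@H](O[C@@H]3C[C@H](C)CC[C@H]3C(C)C)[C@@H]1[C@@H]2C(=O)OC[C@H]2CCC=C(C)C | intermediate
17 | (3E,4R,5R)-5-menthyloxy-4-[(3R,4S)-4-(4-methylpent-3-en-1-yl)-2-oxooxolan-3-yl]-3-(pent-3-yn-1-ylidene)oxolan-2-one | CC#CC/C=C1/C(=O)O[C@@H](O[C@@H]3C[C@H](C)CC[C@H]3C(C)C)[C@@H]1[C@@H]2C(=O)OC[C@H]2CCC=C(C)C | intermediate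
18 | methyl (2E)-2-{(1R)-2,2-dimethoxy-1-[(3R,4S)-4-(4-methylpent-3-en-1-yl)-2-oxooxolan-3-yl]ethyl}hept-2-en-5-ynoate | COC(=O)/C(=C/CC#CC)[C@H](C(OC)OC)[C@@H]1C(=O)OC[C@H]1CCC=C(C)C | intermediate
19 | allylic alcohol lactol (ester of 18 reduced to CH2OH, lactone to lactol; lactol epimers) | OC/C(=C/CC#CC)[C@H](C(OC)OC)[C@@H]1C(O)OC[C@H]1CCC=C(C)C | intermediate
20 | (3R,4S)-3-[(1R,2E)-1-(dimethoxymethyl)-2-formylhept-2-en-5-yn-1-yl]-4-(4-methylpent-3-en-1-yl)oxolan-2-one | O=C/C(=C/CC#CC)[C@H](C(OC)OC)[C@@H]1C(=O)OC[C@H]1CCC=C(C)C | intermediate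
21 | (3R,4S)-3-[(1R,2E)-1,2-bis(dimethoxymethyl)hept-2-en-5-yn-1-yl]-4-(4-methylpent-3-en-1-yl)oxolan-2-one | COC(OC)/C(=C/CC#CC)[C@H](C(OC)OC)[C@@H]1C(=O)OC[C@H]1CCC=C(C)C | intermediate
22 | hydroxy chloromethyl ketone (lactone of 21 opened to CH2OH and C(=O)CH2Cl) | COC(OC)/C(=C/CC#CC)[C@H](C(OC)OC)[C@@H]([C@@H](CO)CCC=C(C)C)C(=O)CCl | intermediate
23 | (2S)-2-[(1R,2R,3E)-1-(chloroacetyl)-2,3-bis(dimethoxymethyl)oct-3-en-6-yn-1-yl]-6-methylhept-5-en-1-yl acetate | COC(OC)/C(=C/CC#CC)[C@H](C(OC)OC)[C@@H]([C@@H](COC(C)=O)CCC=C(C)C)C(=O)CCl | intermediate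
24 | (2S)-2-{(1R,2R,3E)-1-[(1R)-2-chloro-1-hydroxyethyl]-2,3-bis(dimethoxymethyl)oct-3-en-6-yn-1-yl}-6-methylhept-5-en-1-yl acetate | COC(OC)/C(=C/CC#CC)[C@H](C(OC)OC)[C@@H]([C@@H](COC(C)=O)CCC=C(C)C)[C@@H](O)CCl | intermediate
25 | (2S)-2-{(1R,2R,3E)-2,3-bis(dimethoxymethyl)-1-[(2R)-oxiran-2-yl]oct-3-en-6-yn-1-yl}-6-methylhept-5-en-1-yl acetate | COC(OC)/C(=C/CC#CC)[C@H](C(OC)OC)[C@@H]([C@@H](COC(C)=O)CCC=C(C)C)[C@@H]1CO1 | intermediate
26 | diethylborinate of 27 | CC(=O)OC[C@@H](CCC=C(C)C)[C@H]1[C@@H](OB(CC)CC)C/C(C)=C/C/C=C(/C(OC)OC)[C@@H]1C(OC)OC | intermediate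
27 | (2S)-2-[(1R,2R,3E,6E,9S)-2,3-bis(dimethoxymethyl)-9-hydroxy-7-methylcyclonona-3,6-dien-1-yl]-6-methylhept-5-en-1-yl acetate | CC(=O)OC[C@@H](CCC=C(C)C)[C@H]1[C@@H](O)C/C(C)=C/C/C=C(/C(OC)OC)[C@@H]1C(OC)OC | intermediate
28 | (2S)-2-[(1R,2R,3E,6E,9S)-2,3-diformyl-9-hydroxy-7-methylcyclonona-3,6-dien-1-yl]-6-methylhept-5-en-1-yl acetate | CC(=O)OC[C@@H](CCC=C(C)C)[C@H]1[C@@H](O)C/C(C)=C/C/C=C(/C=O)[C@@H]1C=O | target

**Count and risks**

Total: 16 steps. Longest linear sequence: 15 steps (steps 1–3 and 5–16).

Steps most likely to fail:

1. Step 15. The ring may close at the inner alkyne carbon (eight-membered ring with an exocyclic ethylidene), coupling may occur between molecules, or the medium-ring nickelacycle may not form at all. The fallback makes the same bond by a palladium-catalysed intramolecular α-alkenylation of a methyl ketone; it sets out from 21 and comes back at 27. Hydrozirconation of 21 with Cp2Zr(H)Cl (syn addition, zirconium on the methyl-bearing carbon) and iodination should give the (E)-alkenyl iodide lactone F1. MeLi (1 equiv, −78 °C) opens the lactone to the hydroxy methyl ketone F2, and Ac2O/pyridine gives the acetoxy methyl ketone F3. Pd2(dba)3, Xantphos and Cs2CO3 in toluene at high dilution should couple the methyl-side enolate with the alkenyl iodide, whose geometry is retained, to give the cyclononadienone F4. Reduction of F4 with (R)-2-methyl-CBS-oxazaborolidine and catecholborane leads to 27.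

2. Step 5. Facial selectivity may erode if the preferences of the two cyclic partners are mismatched, the butenolide may be deprotonated at its acetal CH, or the acidic aldehyde may protonate enolate 14 without adding to it. The fallback separates the two C–C bond formations and runs the first through an open transition state; it sets out from 9 and comes back at 15. LiN(i-Pr)2 and t-BuMe2SiCl convert 9 into the silyl ketene acetal F5. A Mukaiyama–Michael addition of F5 to 12 (LiClO4, Et2O) and hydrolytic work-up give the bis-lactone F6. The lithium enolate of F6, formed at the unbranched CH2 of the menthyloxy lactone and transmetalated with ZnCl2, is then added to 11 to give 15.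

3. Step 6. The elimination may give an E/Z mixture, and the base may move the new double bond toward the alkyne, because the CH2 between alkene and alkyne is vinylogously acidic. The fallback builds the alkene by Horner–Wadsworth–Emmons olefination; it sets out from 9 and 12 and comes back at 17. Enolate 14 is trapped with (EtO)2P(O)Cl to give the enol phosphate F7. LiN(i-Pr)2 induces the 1,3-shift of phosphorus from oxygen to carbon and gives the α-phosphono lactone F8. Olefination of F8 with 11 (LiCl, DBU, MeCN) should give 17.

Further compounds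
F1 | step 15 | (E)-alkenyl iodide lactone | COC(OC)/C(=C/C/C=C(\C)I)[C@H](C(OC)OC)[C@@H]1C(=O)OC[C@H]1CCC=C(C)C
F2 | step 15 | hydroxy methyl ketone | COC(OC)/C(=C/C/C=C(\C)I)[C@H](C(OC)OC)[C@@H]([C@@H](CO)CCC=C(C)C)C(C)=O
F3 | step 15 | acetoxy methyl ketone | COC(OC)/C(=C/C/C=C(\C)I)[C@H](C(OC)OC)[C@@H]([C@@H](COC(C)=O)CCC=C(C)C)C(C)=O
F4 | step 15 | cyclononadienone | CC(=O)OC[C@@H](CCC=C(C)C)[C@H]1C(=O)C/C(C)=C/C/C=C(/C(OC)OC)[C@@H]1C(OC)OC
F5 | step 5 | silyl ketene acetal of 9 | CC(C)=CCC[C@@H]1COC(O[Si](C)(C)C(C)(C)C)=C1
F6 | step 5 | Michael adduct bis-lactone | O=C1C[C@@H]([C@@H]2C(=O)OC[C@H]2CCC=C(C)C)[C@H](O[C@@H]3C[C@H](C)CC[C@H]3C(C)C)O1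
F7 | step 6 | enol phosphate of the Michael adduct | CCOP(=O)(OCC)OC1=C[C@@H]([C@@H]2C(=O)OC[C@H]2CCC=C(C)C)[C@H](O[C@@H]3C[C@H](C)CC[C@H]3C(C)C)O1
F8 | step 6 | α-phosphono lactone | CCOP(=O)(OCC)C1C(=O)O[C@@H](O[C@@H]3C[C@H](C)CC[C@H]3C(C)C)[C@@H]1[C@@H]2C(=O)OC[C@H]2CCC=C(C)C
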